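**Numbering used throughout.** Ring atoms follow the target: C1 is the alkene carbon carrying C7H2OBz, C2 the allylic carbinol, C3 the benzoate carbon, C4 the second carbinol, C5 the methoxy carbon, C6 the alkene CH. The face carrying O2, O3 and O5 is called β, the face carrying O4 is called α. Locants and descriptors of all monocyclic intermediates use this numbering.

Compounds: 1 2,2-dimethyl-1,3-dioxolane; 2 4-chloro-2,2-dimethyl-1,3-dioxolane; 3 2,2-dimethyl-1,3-dioxole; 4 methyl 2-oxo-2H-pyran-3-carboxylate; 5 bicyclic lactone cycloadduct; 6 hydroxy diester; 7 silyl ether; 8 β-epoxide; 9 half-acid; 10 γ-hydroxy enoate; 11 methyl ether; 12 allylic alcohol; 13 benzoyl chloride; 14 primary benzoate; 15 triol; 16 stannylene acetal (not isolated); 17 target.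

## Analysis of the target

The target is a cyclohexene with one trisubstituted alkene (C1=C6), a benzoyloxymethyl group (C7) on C1 and four contiguous oxygenated stereocentres C2–C5; the SMILES corresponds to 2R,3R,4R,5S. O2 and O3 are cis, O4 is trans to both O3 and O5, so O2, O3 and O5 share the β face and O4 stands alone on the α face. The five oxygens are in four different states: free hydroxyls at O2 and O4, a secondary benzoate at O3, a primary allylic benzoate at O7 and a methyl ether at O5. The difficulty therefore lies less in the carbon skeleton than in controlling four adjacent centres while telling neighbouring oxygens apart. Sensitive points are the benzoates, which can migrate to the adjacent free hydroxyls under base, and the allylic ether and ester, which can ionise under strong acid. The tetraoxygenated ring can also aromatise by elimination. The strategy rests on the 1,4-relation between C7 on C1 and the oxygen on C4, with the cis-dioxygenated C2 and C3 between them. That unit, C7–C1···C4–O4, is the O–C(=O) bridge of the bicyclic lactone formed when a 2-pyrone adds a cis-enediol ether, and C2/C3 are the two dienophile carbons.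

## Retrosynthetic reasoning

**17 to 15 and 13.** The last bond cut is the acyl–O3 bond. Benzoylating O3 at the very end means the secondary benzoate never meets base or acid afterwards, so it cannot migrate. The forward reaction must pick the equatorial O3 of the cis-2,3-diol over the pseudoaxial O2 and over O4; this is done through stannylene acetal 16.

**15 to 14.** O2, O3 and O4 are unmasked together. The isopropylidene acetal on O2/O3 and the silyl ether on O4 are both acid-labile, so one hydrolysis replaces two deprotections and uses no base.

**14 to 12 and 13, then 12 to 11.** The acyl–O7 bond is cut next; in 12 the primary allylic hydroxyl is the only free one, so no selectivity is needed. Alcohol 12 comes from ester 11 by hydride reduction, which brings C7 to its final oxidation level.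

**11 to 10.** The O5–CH3 bond is cut at the stage where O5 is the only free hydroxyl. The forward methylation has to avoid alkoxide formation, because O4 next door carries a silyl group that could migrate.

**10 to 9 to 8.** The C1=C6 alkene and the C5 hydroxyl of 10 are traced back to a C5–C6 epoxide and a carbanion at C1. One carboxyl of a geminal pair on C1 is surplus, and its loss is used to generate that carbanion and move the alkene. Half-acid 9 comes from diester 8 by saponifying one ester; which one does not matter, since C1 becomes trigonal.

**8 to 7.** The oxirane is cut back to the C5=C6 alkene. The forward epoxidation must deliver oxygen to the β face, trans to O4, because the C5–O bond made here is the one kept in the target.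

**7 to 6 to 5.** The silyl group is removed from O4 and the geminal diester is reconnected to O4 as a lactone. In the forward sense, methanolysis of the bridge of 5 releases O4 and turns the bridge carbonyl into the second ester.

**5 to 4 and 3 (key disconnection).** The C1–C2 and C3–C4 bonds are cut. This removes the carbocycle, three stereocentres, C7 and O4 in one stroke and leaves a flat pyrone 4 and a symmetrical enediol ether 3. The forward cycloaddition must be endo and face-selective.

**3 to 2 to 1.** The enol ether double bond of 3 is traced to chloride 2 by dehydrochlorination, and 2 to the saturated ketal 1 by C–H chlorination.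

## Alternatives that were turned down

Alternative 1: Enzymatic cis-dihydroxylation of an arene.
- Disconnection: the C2–O and C3–O bonds are traced to an arene, bromobenzene A1.
- Forward key step: whole-cell toluene dioxygenase oxidation gives (1S,2S)-3-bromocyclohexa-3,5-diene-1,2-diol A2; no ring is formed.
- For: A2 is a single enantiomer with the correct configuration at C2/C3. After acetal protection, the distal alkene can be epoxidised anti to the diol and opened at the allylic C5 by an alcohol, giving the trans O4/O5 pair as ether and free hydroxyl in one step. The vinyl bromide is a handle for C7.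
- Against: it depends on a fermentation or on a labile diene diol. C7 must be added by a separate palladium-catalysed carbonylation on a heavily oxygenated vinyl bromide. O4 is introduced later rather than being in place, and only one enantiomeric series comes from the wild-type enzyme.
- Comparison: this route is probably shorter and its stereochemical steps have closer analogy, so on step economy and certainty it is stronger. The chosen route offers instead a purely chemical, ligand-controlled entry in which three stereocentres, C7 and O4 all come from one cycloaddition of two small achiral compounds, with either enantiomer available.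

Alternative 2: Pinacol closure of an open-chain dialdehyde.
- Disconnection: the C2–C3 bond.
- Forward key step: one-electron reductive coupling by a divalent samarium reagent joins the conjugated C2 aldehyde and the C3 aldehyde of Z-enedial A3. It forms the ring and both carbinol centres, giving cis-diol A4.
- For: C4 and C5 come from the chiral pool already differentiated as silyl ether and methyl ether. Ring and two stereocentres form in one step; chelated ketyl coupling favours the cis-diol, anti to the neighbouring oxygen.
- Against: A3 contains a trisubstituted Z-enal that isomerises easily to the E form, which cannot cyclise. A conjugated aldehyde under one-electron reduction tends to couple at the β-carbon. A3 is also an α-alkoxy aldehyde prone to epimerisation and elimination, and it needs a long linear sequence. In A4, O2 and O3 emerge undifferentiated and O4 and O7 carry the same silyl group.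
- Comparison: the end-game problem (O2 versus O3) is the same as in the chosen route, so neither is ahead there. The chosen key step starts from stable, simple partners and is controlled by a catalyst rather than by a fragile substrate.

Alternative 3: Quinone-monoketal epoxidation.
- Disconnection: the C4–O bond (and a temporary C3–O bond) is traced to the achiral quinone monoketal A5, itself made by dearomatising a phenol.
- Forward key step: a hydroperoxide anion under chiral phase-transfer control epoxidises the unsubstituted enone bond C3=C4, giving epoxide A6.
- For: A5 is reached in very few steps and already holds all six ring carbons and C7. The substituted enone bond is deactivated, so site selectivity is built in.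
- Against: only C4 is set by the key step. C3 has to be inverted by opening the epoxide next to a ketone, C2 arises by carbonyl reduction, and C5 requires turning a ketal into a single methoxy centre. All three rely on substrate control in a nearly flat ring. Enantioselectivity of such epoxidations is variable and the epoxy ketone is base-labile.
- Comparison: up to the key intermediate this route is shorter, which is a real advantage. The chosen cycloaddition sets C2, C3 and C4 at once and leaves only C5 to relay.

Key step: step 3

Remark on the chemistry (assumption): the facial sense of the Cu(OTf)2/(S,S)-tBu-BOX catalyst is assigned from the square-planar chelate model. If it proves to be the reverse, the (R,R)-ligand is used and nothing else changes.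

## Route

Step 1
Reactants: 1 2,2-dimethyl-1,3-dioxolane
Product: 2 4-chloro-2,2-dimethyl-1,3-dioxolane (racemic)
Conditions: SO2Cl2 (1.0 equiv), AIBN (cat.), PhH, 70 °C, N2 sweep; distillation
Reagents that add atoms: sulfuryl chloride, O=S(=O)(Cl)Cl
Why: Radical-chain chlorination; hydrogen abstraction is fastest at the ring C–H next to oxygen, not at the ketal methyl groups, and one equivalent of reagent limits dichlorination. The gaseous acid by-products are swept out so that the ketal is not cleaved.

Step 2
Reactants: 2 4-chloro-2,2-dimethyl-1,3-dioxolane
Product: 3 2,2-dimethyl-1,3-dioxole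
Conditions: KOtBu (1.2 equiv), tetraglyme, 0 to 60 °C, product distilled out into a cold trap; fractional redistillation
Reagents that add atoms: none
Why: E2 dehydrochlorination of an α-chloro ether by a hindered base, the same operation that converts chlorinated cyclic carbonates into enediol carbonates. The volatile enol ether leaves the high-boiling medium as it forms, co-distilled tert-butanol is removed by the redistillation, and the product is kept cold over base.

Step 3
Reactants: 4 methyl 2-oxo-2H-pyran-3-carboxylate; 3 2,2-dimethyl-1,3-dioxole
Product: 5 methyl (1R,4S,5R,6S)-5,6-(isopropylidenedioxy)-3-oxo-2-oxabicyclo[2.2.2]oct-7-ene-4-carboxylate (endo acetonide)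
Conditions: Cu(OTf)2 (10 mol%), (S,S)-tBu-BOX (11 mol%), 4 Å MS, CH2Cl2, −40 °C; dienophile in threefold excess
Reagents that add atoms: none
Why: Inverse-electron-demand Diels–Alder reaction: the lactone and ester carbonyls of 4 chelate divalent copper, which lowers the LUMO of the pyrone diene, and the electron-rich alkene of 3 adds across pyrone C3 and C6 in a concerted but asynchronous [4+2], the bond to C6 (target C4–C3) running ahead of the bond to C3 (target C1–C2). The closest known reaction type is the chiral-Lewis-acid-catalysed cycloaddition of 3-carboalkoxy-2-pyrones with vinyl ethers and cyclic enol ethers, of which 3 is a doubly oxygenated member. The carbocycle closes intermolecularly through a boat-shaped transition state as the third bridge of a 2-oxabicyclo[2.2.2]octene, both new bonds forming suprafacially on one pyrone face, and every atom of both partners is kept in the adduct. The cis relation of C5 and C6 (target C2 and C3) is fixed by the ring of the dienophile. Their relation to the bridgeheads is fixed by the endo mode, which places the dioxolane over the C7=C8 bridge, away from the lactone bridge and the metal–ligand fragment, and is favoured by secondary overlap of the enediol oxygens with the diene; this is what later puts O2/O3 trans to O4. The absolute configuration at C1, C4, C5 and C6 is set by the ligand: in the square-planar chelate the tert-butyl group beside the lactone carbonyl shields one pyrone face, and the dienophile is expected to add to the face from which the ring numbering O1 to C6 runs counterclockwise. The step therefore needs face and endo selectivity, secured by two-point binding of 4 to the C2-symmetric complex, and a low temperature so that 3 does not oligomerise and 5 does not lose CO2.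

Step 4
Reactants: 5 bicyclic lactone cycloadduct
Product: 6 dimethyl (2R,3S,4R)-4-hydroxy-2,3-(isopropylidenedioxy)cyclohex-5-ene-1,1-dicarboxylate
Conditions: NaOMe (0.3 equiv), MeOH, 0 °C; aq. NH4Cl
Reagents that add atoms: methanol, CO
Why: Transesterification of the strained bridged lactone: methoxide adds to the lactone carbonyl and the bridge opens, releasing the boat-shaped bicycle and freeing O4. Both carbonyls on C1 are now methyl esters, so C1 is no longer stereogenic, and because C1 is quaternary no epimerisation or elimination can follow. C2, C3 and C4 are untouched.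

Step 5
Reactants: 6 hydroxy diester
Product: 7 dimethyl (2R,3R,4R)-4-(tert-butyldimethylsilyloxy)-2,3-(isopropylidenedioxy)cyclohex-5-ene-1,1-dicarboxylate
Conditions: TBSOTf (1.3 equiv), 2,6-lutidine (2 equiv), CH2Cl2, −78 to 0 °C
Reagents that add atoms: tert-butyldimethylsilyl trifluoromethanesulfonate, CC(C)(C)[Si](C)(C)OS(=O)(=O)C(F)(F)F
Why: Silylation of the only free hydroxyl; the triflate is needed because O4 is secondary and flanked by C3. The group blocks O4 for the later methylation of O5 and turns O4 from a syn-directing hydroxyl into a steric shield of the α face.

Step 6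
Reactants: 7 silyl ether
Product: 8 dimethyl (2R,3R,4R,5S,6S)-4-(tert-butyldimethylsilyloxy)-5,6-epoxy-2,3-(isopropylidenedioxy)cyclohexane-1,1-dicarboxylate (oxirane on the β face, cis to the acetonide, trans to O4)
Conditions: mCPBA (2 equiv), NaHCO3, CH2Cl2, 0 °C to rt
Reagents that add atoms: 3-chloroperoxybenzoic acid, OOC(=O)c1cccc(Cl)c1
Why: Prilezhaev epoxidation with concerted syn oxygen transfer, so C5 and C6 are set together. In the favoured half-chair (O3 and the silyloxy group equatorial, O2 axial) the silyloxy group at C4 and the pseudoaxial ester on C1 screen the α face at both allylic positions, so the peracid should add to the β face. The bicarbonate buffer protects the acetal and the new epoxide from the acid by-product.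

Step 7
Reactants: 8 β-epoxide
Product: 9 (2R,3R,4R,5S,6S)-4-(tert-butyldimethylsilyloxy)-5,6-epoxy-2,3-(isopropylidenedioxy)-1-(methoxycarbonyl)cyclohexane-1-carboxylic acid (both C1 epimers)
Conditions: LiOH·H2O (1.1 equiv), THF/MeOH/H2O, 0 °C to rt; then 1 M HCl to pH 4, 0 °C
Reagents that add atoms: lithium hydroxide, [Li+].[OH-]
Why: Saponification of one ester of a malonate-type pair; the first carboxylate formed shuts down attack at the second ester by its charge. Either ester may react, since C1 becomes trigonal in the next step. Epoxide, silyl ether and acetal tolerate hydroxide at room temperature and a brief cold acidification.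

Step 8
Reactants: 9 half-acid
Product: 10 methyl (2R,3R,4R,5S)-4-(tert-butyldimethylsilyloxy)-5-hydroxy-2,3-(isopropylidenedioxy)cyclohex-1(6)-ene-1-carboxylate
Conditions: pyridine, 110 °C
Reagents that add atoms: none
Why: Decarboxylation of a malonic half-ester coupled to E1cB ring opening of a β,γ-epoxy ester: loss of CO2 from the pyridinium carboxylate leaves the ester enolate at C1, which expels the C6–O bond of the oxirane (for the epimer with the carboxylate anti to that bond the two events can merge into a Grob-type fragmentation). The C5–O bond is not touched, so O5 keeps the β configuration set in step 6 and the alkene arrives at C1=C6 in conjugation with the ester. Both C1 epimers of 9 converge on the same product.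

Step 9
Reactants: 10 γ-hydroxy enoate
Product: 11 methyl (2R,3R,4R,5S)-4-(tert-butyldimethylsilyloxy)-2,3-(isopropylidenedioxy)-5-methoxycyclohex-1(6)-ene-1-carboxylate
Conditions: Me3OBF4 (3 equiv), 1,8-bis(dimethylamino)naphthalene (4 equiv), 4 Å MS, CH2Cl2, 0 °C to rt
Reagents that add atoms: trimethyloxonium tetrafluoroborate, C[O+](C)C.F[B-](F)(F)F
Why: O-Methylation of the only free hydroxyl by an oxonium salt with a non-nucleophilic proton scavenger. No alkoxide is generated, so the silyl group cannot migrate from O4 to O5 and the γ-oxygenated enoate is not exposed to base.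

Step 10
Reactants: 11 methyl ether
Product: 12 [(2R,3R,4R,5S)-4-(tert-butyldimethylsilyloxy)-2,3-(isopropylidenedioxy)-5-methoxycyclohex-1(6)-en-1-yl]methanol
Conditions: iBu2AlH (2.5 equiv), CH2Cl2, −78 °C; aq. KNaC4H4O6
Reagents that add atoms: none
Why: 1,2-Reduction of the α,β-unsaturated ester to the allylic alcohol by an electrophilic aluminium hydride, which does not reduce the conjugated alkene. Acetal, silyl ether and methyl ether are inert at −78 °C.

Step 11
Reactants: 12 allylic alcohol; 13 benzoyl chloride
Product: 14 [(2R,3R,4R,5S)-4-(tert-butyldimethylsilyloxy)-2,3-(isopropylidenedioxy)-5-methoxycyclohex-1(6)-en-1-yl]methyl benzoate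
Conditions: BzCl (1.2 equiv), pyridine, DMAP (cat.), CH2Cl2, 0 °C
Reagents that add atoms: benzoyl chloride (13), O=C(Cl)c1ccccc1
Why: Acylation of the only free hydroxyl, a primary allylic one, so no selectivity question arises.

Step 12
Reactants: 14 primary benzoate
Product: 15 [(2R,3R,4S,5S)-2,3,4-trihydroxy-5-methoxycyclohex-1(6)-en-1-yl]methyl benzoate
Conditions: TFA/H2O/THF (3:1:1), 0 °C to rt
Reagents that add atoms: none
Why: Acid hydrolysis removes the isopropylidene acetal and the silyl ether in one operation; the benzoate is stable to aqueous acid. The low temperature keeps the allylic ether and allylic ester from ionising, and no base is present that could move the benzoate.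

Step 13
Reactants: 15 triol; 13 benzoyl chloride
Product: 17 [(2R,3R,4R,5S)-3-(benzoyloxy)-2,4-dihydroxy-5-methoxycyclohex-1(6)-en-1-yl]methyl benzoate (target; systematic ring numbering gives 3S,4R,5R,6R), via dimethylstannylene acetal 16 (not isolated)
Conditions: Me2SnCl2 (5 mol%), BzCl (1.1 equiv), iPr2NEt (2 equiv), THF, rt
Reagents that add atoms: benzoyl chloride (13), O=C(Cl)c1ccccc1
Why: Organotin-catalysed regioselective benzoylation: the cis-2,3-diol forms a five-membered stannylene acetal in which the equatorial oxygen is the one acylated. In the half-chair of 15, O3, O4 and O5 are (pseudo)equatorial and O2 is pseudoaxial, which is the axial/equatorial/equatorial pattern of a rhamnopyranoside 2,3,4-triol, where tin-mediated acylation goes to O3. The isolated O4 is not activated, and the mild conditions at room temperature leave the C7 benzoate in place.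

## Compound list

1 | 2,2-dimethyl-1,3-dioxolane | CC1(C)OCCO1 | starting material
2 | 4-chloro-2,2-dimethyl-1,3-dioxolane (racemic) | CC1(C)OCC(Cl)O1 | intermediate
3 | 2,2-dimethyl-1,3-dioxole | CC1(C)OC=CO1 | intermediate
4 | methyl 2-oxo-2H-pyran-3-carboxylate | COC(=O)C1=CC=COC1=O | starting material
5 | methyl (1R,4S,5R,6S)-5,6-(isopropylidenedioxy)-3-oxo-2-oxabicyclo[2.2.2]oct-7-ene-4-carboxylate | C1=C[C@@]2(C(=O)OC)[C@H]3OC(C)(C)O[C@H]3[C@@H]1OC2=O | intermediate
6 | dimethyl (2R,3S,4R)-4-hydroxy-2,3-(isopropylidenedioxy)cyclohex-5-ene-1,1-dicarboxylate | C1=CC(C(=O)OC)(C(=O)OC)[C@H]2OC(C)(C)O[C@H]2[C@@H]1O | intermediate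
7 | dimethyl (2R,3R,4R)-4-(tert-butyldimethylsilyloxy)-2,3-(isopropylidenedioxy)cyclohex-5-ene-1,1-dicarboxylate | C1=CC(C(=O)OC)(C(=O)OC)[C@H]2OC(C)(C)O[C@H]2[C@@H]1O[Si](C)(C)C(C)(C)C | intermediate
8 | dimethyl (2R,3R,4R,5S,6S)-4-(tert-butyldimethylsilyloxy)-5,6-epoxy-2,3-(isopropylidenedioxy)cyclohexane-1,1-dicarboxylate | O1[C@H]2[C@@H]1C(C(=O)OC)(C(=O)OC)[C@H]3OC(C)(C)O[C@H]3[C@@H]2O[Si](C)(C)C(C)(C)C | intermediate
9 | (2R,3R,4R,5S,6S)-4-(tert-butyldimethylsilyloxy)-5,6-epoxy-2,3-(isopropylidenedioxy)-1-(methoxycarbonyl)cyclohexane-1-carboxylic acid, both C1 epimers (C1 left undefined) | O1[C@H]2[C@@H]1C(C(=O)O)(C(=O)OC)[C@H]3OC(C)(C)O[C@H]3[C@@H]2O[Si](C)(C)C(C)(C)C | intermediate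
10 | methyl (2R,3R,4R,5S)-4-(tert-butyldimethylsilyloxy)-5-hydroxy-2,3-(isopropylidenedioxy)cyclohex-1(6)-ene-1-carboxylate | O[C@H]1C=C(C(=O)OC)[C@H]2OC(C)(C)O[C@H]2[C@@H]1O[Si](C)(C)C(C)(C)C | intermediate
11 | methyl (2R,3R,4R,5S)-4-(tert-butyldimethylsilyloxy)-2,3-(isopropylidenedioxy)-5-methoxycyclohex-1(6)-ene-1-carboxylate | CO[C@H]1C=C(C(=O)OC)[C@H]2OC(C)(C)O[C@H]2[C@@H]1O[Si](C)(C)C(C)(C)C | intermediate
12 | [(2R,3R,4R,5S)-4-(tert-butyldimethylsilyloxy)-2,3-(isopropylidenedioxy)-5-methoxycyclohex-1(6)-en-1-yl]methanol | CO[C@H]1C=C(CO)[C@H]2OC(C)(C)O[C@H]2[C@@H]1O[Si](C)(C)C(C)(C)C | intermediate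
13 | benzoyl chloride | O=C(Cl)c1ccccc1 | starting material
14 | [(2R,3R,4R,5S)-4-(tert-butyldimethylsilyloxy)-2,3-(isopropylidenedioxy)-5-methoxycyclohex-1(6)-en-1-yl]methyl benzoate | CO[C@H]1C=C(COC(=O)c3ccccc3)[C@H]2OC(C)(C)O[C@H]2[C@@H]1O[Si](C)(C)C(C)(C)C | intermediate
15 | [(2R,3R,4S,5S)-2,3,4-trihydroxy-5-methoxycyclohex-1(6)-en-1-yl]methyl benzoate | CO[C@H]1C=C(COC(=O)c2ccccc2)[C@@H](O)[C@@H](O)[C@@H]1O | intermediate
16 | 2,3-O-dimethylstannylene acetal of 15 (not isolated) | CO[C@H]1C=C(COC(=O)c3ccccc3)[C@H]2O[Sn](C)(C)O[C@H]2[C@@H]1O | intermediate
17 | [(2R,3R,4R,5S)-3-(benzoyloxy)-2,4-dihydroxy-5-methoxycyclohex-1(6)-en-1-yl]methyl benzoate | CO[C@H]1C=C(COC(=O)c2ccccc2)[C@@H](O)[C@@H](OC(=O)c2ccccc2)[C@@H]1O | target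

## Step count and least certain steps

Total: 13 steps. Longest linear sequence: 13 steps (1 to 17); 4 and 13 are bought and enter at steps 3, 11 and 13.

**Step 3 (key step).** Facial discrimination may be insufficient, because pyrone C6 lies far from the tert-butyl groups of the ligand. Endo selectivity may erode, the enediol ether may oligomerise on the Lewis acid, or the adduct may lose CO2 on warming. Fallback, from 4 and 3 back to 6: the cycloaddition is run without Lewis acid under high pressure (about 10 kbar, CH2Cl2, rt). This gives 5 together with the enantiomeric adduct F1. Methanolysis as in step 4 gives 6 and the enantiomeric hydroxy diester F2. Lipase-catalysed acetylation (Pseudomonas cepacia lipase, vinyl acetate, tert-butyl methyl ether) should, by the empirical size rule for secondary alcohols, acylate the 4R alcohol to the acetate F3. F3 is separated from unreacted F2 and methanolysed (K2CO3, MeOH) to return to 6.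

**Step 6.** The peracid may attack the α face, because the β face carries the axial acetal oxygen at C2; the doubly deactivated alkene may also react sluggishly. Fallback, from 5 back to 11 (it replaces steps 4–9 and gives up the bridge oxygen as the source of O4): heating 5 in toluene at 110 °C expels CO2 by cycloreversion and gives the dienyl ester F4. mCPBA epoxidises its C4=C5 alkene, remote from the ester, anti to the allylic acetal oxygen to give the vinyl epoxide F5. Camphorsulfonic acid in MeOH opens F5 at the allylic C5 with inversion, giving the trans hydroxy ether F6. TBSOTf and 2,6-lutidine then give 11.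

**Step 8.** The carboxylate may open the oxirane intramolecularly instead of losing CO2. The enolate may be protonated before ring opening. The silyl group may shift from O4 to the new O5. Fallback, from 9 back to 10: Barton radical decarboxylation. DCC and N-hydroxypyridine-2-thione (DMAP cat., CH2Cl2, dark) convert 9 into the thiohydroxamate ester F7. Photolysis with visible light and tert-butyl thiol at 0 °C gives the C1 radical, which opens the oxirane to the allyloxy radical; the thiol reduces this to 10.

**Step 13.** O2 or O4 may be acylated in competition, the new benzoate may migrate from O3 to a neighbouring hydroxyl, or the C7 benzoate may move to O2. Fallback, from 12 back to 17 (protecting-group control in place of catalyst control, replacing steps 11–13): 80% aqueous AcOH at 40 °C removes only the acetal and gives the silyl triol F8. tBu2Si(OTf)2 and 2,6-lutidine then close a six-membered ring across the 1,3-related O7 and O2 and give the cyclic silylene F9, in which O3 is the only free hydroxyl. Acylation with 13, pyridine and DMAP gives the O3 benzoate F10. HF·pyridine in THF removes both silicon groups and gives the triol monobenzoate F11. Finally 13 with 2,4,6-collidine at −40 °C benzoylates the primary allylic hydroxyl selectively and gives 17.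

## Further compounds

F1 | step 3 | methyl (1S,4R,5S,6R)-5,6-(isopropylidenedioxy)-3-oxo-2-oxabicyclo[2.2.2]oct-7-ene-4-carboxylate (enantiomer of 5) | C1=C[C@]2(C(=O)OC)[C@@H]3OC(C)(C)O[C@@H]3[C@H]1OC2=O
F2 | step 3 | dimethyl (2S,3R,4S)-4-hydroxy-2,3-(isopropylidenedioxy)cyclohex-5-ene-1,1-dicarboxylate (enantiomer of 6) | C1=CC(C(=O)OC)(C(=O)OC)[C@@H]2OC(C)(C)O[C@@H]2[C@H]1O
F3 | step 3 | dimethyl (2R,3S,4R)-4-acetoxy-2,3-(isopropylidenedioxy)cyclohex-5-ene-1,1-dicarboxylate (acetate of 6) | C1=CC(C(=O)OC)(C(=O)OC)[C@H]2OC(C)(C)O[C@H]2[C@@H]1OC(C)=O
F4 | step 6 | methyl (3aR,7aS)-2,2-dimethyl-3a,7a-dihydro-1,3-benzodioxole-4-carboxylate (C1=C6, C4=C5 diene ester) | COC(=O)C1=CC=C[C@@H]2OC(C)(C)O[C@H]12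
F5 | step 6 | C4,C5-epoxide of F4, oxirane on the α face, anti to the acetal | COC(=O)C1=C[C@H]3O[C@H]3[C@@H]2OC(C)(C)O[C@H]12
F6 | step 6 | methyl (2R,3S,4R,5S)-4-hydroxy-2,3-(isopropylidenedioxy)-5-methoxycyclohex-1(6)-ene-1-carboxylate | CO[C@H]1C=C(C(=O)OC)[C@H]2OC(C)(C)O[C@H]2[C@@H]1O
F7 | step 8 | 2-thioxopyridin-1(2H)-yl ester of half-acid 9 (both C1 epimers) | O1[C@H]2[C@@H]1C(C(=O)ON4C=CC=CC4=S)(C(=O)OC)[C@H]3OC(C)(C)O[C@H]3[C@@H]2O[Si](C)(C)C(C)(C)C
F8 | step 13 | 12 without the isopropylidene group (O2, O3, O7 free; O4 silyl ether) | CO[C@H]1C=C(CO)[C@@H](O)[C@@H](O)[C@@H]1O[Si](C)(C)C(C)(C)C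
F9 | step 13 | 2,7-O-(di-tert-butylsilylene) derivative of F8 (O3 free) | CO[C@H]1C=C2CO[Si](C(C)(C)C)(C(C)(C)C)O[C@H]2[C@@H](O)[C@@H]1O[Si](C)(C)C(C)(C)C
F10 | step 13 | 3-O-benzoate of F9 | CO[C@H]1C=C2CO[Si](C(C)(C)C)(C(C)(C)C)O[C@H]2[C@@H](OC(=O)c3ccccc3)[C@@H]1O[Si](C)(C)C(C)(C)C
F11 | step 13 | 3-O-benzoyl triol (O2, O4, O7 free; O5 methyl ether) | CO[C@H]1C=C(CO)[C@@H](O)[C@@H](OC(=O)c2ccccc2)[C@@H]1O
A1 | alternative 1 | bromobenzene | Brc1ccccc1
A2 | alternative 1 | (1S,2S)-3-bromocyclohexa-3,5-diene-1,2-diol | C1=C(Br)[C@@H](O)[C@@H](O)C=C1
A3 | alternative 2 | Z-enedial carrying tert-butyldimethylsilyl ethers on O4 and O7 and a methyl ether on O5 (target numbering; aldehydes at C2 and C3) | O=C[C@H](O[Si](C)(C)C(C)(C)C)[C@@H](OC)/C=C(\C=O)CO[Si](C)(C)C(C)(C)C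
A4 | alternative 2 | cyclohexene cis-2,3-diol carrying tert-butyldimethylsilyl ethers on O4 and O7 and a methyl ether on O5 (target numbering) | CO[C@H]1C=C(CO[Si](C)(C)C(C)(C)C)[C@@H](O)[C@@H](O)[C@@H]1O[Si](C)(C)C(C)(C)C
A5 | alternative 3 | 2-[(tert-butyldimethylsilyloxy)methyl]-4,4-dimethoxycyclohexa-2,5-dien-1-one | COC1(OC)C=C(CO[Si](C)(C)C(C)(C)C)C(=O)C=C1
A6 | alternative 3 | epoxide of A5 at the unsubstituted enone bond (target C3 and C4), oxirane on the face that later carries the C4 hydroxyl | COC1(OC)C=C(CO[Si](C)(C)C(C)(C)C)C(=O)[C@@H]2O[C@H]12
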